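The synthesis rests on cutting both bonds that flank the C6–C7 edge of the benzene ring of the dihydrobenzofuran: C6–OH and C7–C(=O). That edge lies next to C7a–O1, so the O1/acyl/OH triad is the pattern left when a carboxylate adds to a 3-alkoxyaryne and the acyl group then shifts from oxygen to carbon. One operation therefore delivers the phenol oxygen and the intact (S)-2-methylbutanoyl group regioselectively, without Lewis acid. The precursor is the 2S-configured 2-isopropenyl-2,3-dihydrobenzofuran bearing Et3Si on C7, a triflate on C6–O and a fluoride-inert MOM ether on C4–O. The pyrone is attached last at C5 through a one-carbon Mannich link.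

Key step: step 7

Remark on the chemistry: the target SMILES reads as 2S at the ring carbon and S at the side-chain carbon. It is assumed that the ligand antipode opposite to the one giving 2R-isopropenyl dihydrobenzofurans delivers the 2S series, and this should be confirmed on the first chiral intermediate.

Step 1
Reactants: 1 phloroglucinol (benzene-1,3,5-triol)
Product: 2 2-iodobenzene-1,3,5-triol
Conditions: I2 (1.0 equiv), NaHCO3 (1.1 equiv), THF–H2O 1:1, 0 °C, dark
Reagents that add atoms: iodine, II
Why: Electrophilic aromatic iodination of the phenoxide, in which the three ring C–H positions are equivalent so no regiochemical question arises, and one equivalent of iodine under bicarbonate buffering should stop at the monoiodide, which is used at once.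

Step 2
Reactants: 2 2-iodobenzene-1,3,5-triol; 3 isoprene
Product: 4 (2S)-2-(prop-1-en-2-yl)-2,3-dihydro-1-benzofuran-4,6-diol
Conditions: Pd2(dba)3·CHCl3 (2.5 mol %), chiral sulfinamide–monophosphine ligand (TY-Phos class, antipode giving 2S, 10 mol %), NaOPh (2.2 equiv), isoprene (5 equiv), THF, 70 °C, sealed tube, argon
Reagents that add atoms: none
Why: Asymmetric Larock-type heteroannulation (Heck/Tsuji–Trost cascade), in which oxidative addition into C–I, carbopalladation at the unsubstituted vinyl terminus of isoprene and 5-exo attack of either symmetry-related hydroxyl next to the former iodide on the internal terminus of the 2-methyl-π-allylpalladium close the ring, and the ligand sets C2 as S in the C–O bond-forming event because the allyl faces interconvert through the CH2 terminus.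

Step 3
Reactants: 4 (2S)-2-(prop-1-en-2-yl)-2,3-dihydro-1-benzofuran-4,6-diol
Product: 5 (2S)-2-(prop-1-en-2-yl)-4,6-bis(triethylsilyloxy)-2,3-dihydro-1-benzofuran
Conditions: Et3SiCl (2.3 equiv), imidazole (3 equiv), CH2Cl2, 0 °C → rt
Reagents that add atoms: triethylsilyl chloride, CC[Si](Cl)(CC)CC
Why: Standard phenol silylation, with triethylsilyl chosen as the smallest group whose aryl ethers survive bromination and chromatography while staying readily attacked by fluoride once it sits on carbon (a tert-butyl-bearing silyl group on carbon would be sluggish), and with enough bulk to shield C5.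

Step 4
Reactants: 5 (2S)-2-(prop-1-en-2-yl)-4,6-bis(triethylsilyloxy)-2,3-dihydro-1-benzofuran
Product: 6 (2S)-7-bromo-2-(prop-1-en-2-yl)-4,6-bis(triethylsilyloxy)-2,3-dihydro-1-benzofuran
Conditions: NBS (1.0 equiv), CH2Cl2, −40 °C, dark
Reagents that add atoms: N-bromosuccinimide, O=C1CCC(=O)N1Br
Why: Electrophilic aromatic bromination, in which the trioxygenated ring should react far faster than the 1,1-disubstituted alkene under cold, dark, anhydrous conditions, and C7 (one silyloxy neighbour plus the tied-back O1, the analogue of C8 in 5,7-dioxygenated chromans) is favoured over C5, which is wedged between two triethylsilyloxy groups.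

Step 5
Reactants: 6 (2S)-7-bromo-2-(prop-1-en-2-yl)-4,6-bis(triethylsilyloxy)-2,3-dihydro-1-benzofuran
Product: 10 (2S)-4-hydroxy-2-(prop-1-en-2-yl)-7-(triethylsilyl)-2,3-dihydro-1-benzofuran-6-yl trifluoromethanesulfonate, via C7-aryllithium 7 (not isolated), via lithium C6-phenoxide 8 (not isolated), via C4-O-silyl triflate 9 (not isolated)
Conditions: n-BuLi (1.05 equiv), THF, −78 → 0 °C; Tf2O (1.2 equiv), −78 °C; aq. NaHCO3; then PPTS (10 mol %), MeOH, 0 °C → rt
Reagents that add atoms: triflic anhydride, O=S(=O)(OS(=O)(=O)C(F)(F)F)C(F)(F)F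
Why: Bromine–lithium exchange followed by a retro-Brook (1,3 O→C) silyl shift, in which only the C6–O silyl group is ortho to C7–Li and so it alone migrates, the released C6 phenoxide is triflated in situ, and mild methanolysis then strips the remaining C4–O silyl ether without touching the C–Si bond, the triflate or the allylic ether.

Step 6
Reactants: 10 (2S)-4-hydroxy-2-(prop-1-en-2-yl)-7-(triethylsilyl)-2,3-dihydro-1-benzofuran-6-yl trifluoromethanesulfonate
Product: 11 (2S)-4-(methoxymethoxy)-2-(prop-1-en-2-yl)-7-(triethylsilyl)-2,3-dihydro-1-benzofuran-6-yl trifluoromethanesulfonate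
Conditions: MOMCl (1.5 equiv), i-Pr2NEt (2 equiv), CH2Cl2, 0 °C → rt
Reagents that add atoms: chloromethyl methyl ether, COCCl
Why: Phenol O-alkylation to a formaldehyde acetal, needed because a silyl ether on C4–O would be cleaved by fluoride before or alongside the C–Si bond and the freed phenoxide would compete with the carboxylate for the aryne, whereas the MOM ether is inert to fluoride, carboxylate and heat.

Step 7
Reactants: 11 (2S)-4-(methoxymethoxy)-2-(prop-1-en-2-yl)-7-(triethylsilyl)-2,3-dihydro-1-benzofuran-6-yl trifluoromethanesulfonate; 12 (S)-2-methylbutanoic acid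
Product: 17 (S)-1-[(2S)-6-hydroxy-4-(methoxymethoxy)-2-(prop-1-en-2-yl)-2,3-dihydro-1-benzofuran-7-yl]-2-methylbutan-1-one, via caesium carboxylate 13 (not isolated), via C6–C7 aryne 14 (not isolated), via C7 aryl anion 15 (not isolated), via caesium C6-phenoxide 16 (not isolated)
Conditions: 12 (3 equiv), Cs2CO3 (1.5 equiv), MeOH, rt, evaporate, dry (PhMe azeotrope, 80 °C, vacuum); then 11, CsF (4 equiv, dried), THF (0.02 M), 125 °C, sealed tube; 0.5 M HCl work-up
Reagents that add atoms: none
Why: Fluoride attacks the C7 silicon, triflate leaves C6 and aryne 14 is released slowly; carboxylate 13 adds through oxygen at C6, and the resulting C7 anion 15 attacks its own ester carbonyl through a four-membered alkoxide that opens to the C7 ketone and C6 phenoxide 16, so C6–O and C7–C(acyl) arise in one operation. The closest known reaction type is the fluoride-induced insertion of arynes from o-silylaryl triflates into the C–O bond of carboxylic acids to give o-hydroxyaryl ketones, in effect an anionic ortho-Fries shift, with the orientation established for 3-alkoxyarynes. No ring is closed and no stereocentre is made: C2 is a spectator, and Cα of the acyl group is carried over untouched because the productive path never removes its proton and fluoride, carboxylate and phenoxide are too weak to enolise the ketone of 16. Attack at C6 and not C7 is secured by the substrate itself, since the inductive pull of O1 on C7a and the angle strain of the fused five-membered ring both widen the aryne angle at C6 and leave the charge on C7 next to oxygen. Acyl shift must beat protonation of C7, which is why the dried caesium salt replaces the free acid, THF replaces acetonitrile and the mixture is run hot and dilute. Excess carboxylate and the fluoride-inert MOM ether keep competing phenoxide away from the aryne.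

Step 8
Reactants: 17 (S)-1-[(2S)-6-hydroxy-4-(methoxymethoxy)-2-(prop-1-en-2-yl)-2,3-dihydro-1-benzofuran-7-yl]-2-methylbutan-1-one
Product: 18 (S)-1-[(2S)-4,6-dihydroxy-2-(prop-1-en-2-yl)-2,3-dihydro-1-benzofuran-7-yl]-2-methylbutan-1-one
Conditions: conc. HCl (cat.), MeOH–THF, 40 °C
Reagents that add atoms: none
Why: Acid-catalysed acetal methanolysis, in which the oxocarbenium path of the MOM ether is far easier than ionisation of the secondary allylic C2–O1 bond or protonation of the inductively deactivated isopropenyl group, methanol traps the formaldehyde unit before C5 can, and the hydrogen-bonded aryl ketone should not enolise under catalytic acid.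

Step 9
Reactants: 18 (S)-1-[(2S)-4,6-dihydroxy-2-(prop-1-en-2-yl)-2,3-dihydro-1-benzofuran-7-yl]-2-methylbutan-1-one; 19 Eschenmoser's salt (N,N-dimethylmethyleneiminium iodide)
Product: 20 (S)-1-[(2S)-5-[(dimethylamino)methyl]-4,6-dihydroxy-2-(prop-1-en-2-yl)-2,3-dihydro-1-benzofuran-7-yl]-2-methylbutan-1-one
Conditions: 19 (1.1 equiv), CH2Cl2, 0 °C → rt; aq. NaHCO3 wash; used crude
Reagents that add atoms: none
Why: Mannich aminomethylation with a preformed iminium salt, in which C5 is the only free ring carbon and is activated by both flanking hydroxyls, so a single product is possible and no free formaldehyde is present that could bridge two arenes.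

Step 10
Reactants: 21 pentan-3-one
Product: 22 (Z)-3-(trimethylsilyloxy)pent-2-ene
Conditions: TMSOTf (1.1 equiv), Et3N (1.3 equiv), CH2Cl2, 0 °C
Reagents that add atoms: trimethylsilyl triflate, C[Si](C)(C)OS(=O)(=O)C(F)(F)F
Why: Soft enolisation and O-silylation of a symmetrical ketone, so only one constitutional silyl enol ether can form, and its alkene geometry is lost in the next step.

Step 11
Reactants: 22 (Z)-3-(trimethylsilyloxy)pent-2-ene; 23 malonyl dichloride
Product: 24 6-ethyl-4-hydroxy-5-methyl-2H-pyran-2-one
Conditions: 23 (1.0 equiv), Et2O, −78 °C → rt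
Reagents that add atoms: none
Why: Known [3+3] cyclocondensation of silyl enol ethers with malonyl dichloride, in which C-acylation at the enol carbon and then O-acylation of the re-enolised ketone by the second acid chloride close the lactone, which tautomerises to the 4-hydroxy-2-pyrone.

Step 12
Reactants: 20 (S)-1-[(2S)-5-[(dimethylamino)methyl]-4,6-dihydroxy-2-(prop-1-en-2-yl)-2,3-dihydro-1-benzofuran-7-yl]-2-methylbutan-1-one; 24 6-ethyl-4-hydroxy-5-methyl-2H-pyran-2-one
Product: 26 target CNP0261501.1, 3-{[(2S)-4,6-dihydroxy-7-[(2S)-2-methylbutanoyl]-2-(prop-1-en-2-yl)-2,3-dihydro-1-benzofuran-5-yl]methyl}-6-ethyl-4-hydroxy-5-methyl-2H-pyran-2-one, via ortho-quinone methide 25 (not isolated)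
Conditions: 24 (2 equiv), 1,4-dioxane, 90 °C, argon
Reagents that add atoms: none
Why: Thermal loss of dimethylamine from the Mannich base gives the C4=O/C5=CH2 ortho-quinone methide, which is captured by conjugate addition of C3 of the acidic 4-hydroxy-2-pyrone, a known Mannich-base alkylation of cyclic 1,3-dicarbonyl nucleophiles that is driven by rearomatisation, with the excess pyrone buffering the amine and no free ring carbon left for arene–arene bridging.

Compound list
1 | phloroglucinol (benzene-1,3,5-triol) | Oc1cc(O)cc(O)c1 | starting material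
2 | 2-iodobenzene-1,3,5-triol | Oc1cc(O)c(I)c(O)c1 | intermediate
3 | isoprene | C=CC(C)=C | starting material
4 | (2S)-2-(prop-1-en-2-yl)-2,3-dihydro-1-benzofuran-4,6-diol | C=C(C)[C@@H]1Cc2c(O)cc(O)cc2O1 | intermediate
5 | (2S)-2-(prop-1-en-2-yl)-4,6-bis(triethylsilyloxy)-2,3-dihydro-1-benzofuran | C=C(C)[C@@H]1Cc2c(O[Si](CC)(CC)CC)cc(O[Si](CC)(CC)CC)cc2O1 | intermediate
6 | (2S)-7-bromo-2-(prop-1-en-2-yl)-4,6-bis(triethylsilyloxy)-2,3-dihydro-1-benzofuran | C=C(C)[C@@H]1Cc2c(O[Si](CC)(CC)CC)cc(O[Si](CC)(CC)CC)c(Br)c2O1 | intermediate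
7 | [(2S)-2-(prop-1-en-2-yl)-4,6-bis(triethylsilyloxy)-2,3-dihydro-1-benzofuran-7-yl]lithium | C=C(C)[C@@H]1Cc2c(O[Si](CC)(CC)CC)cc(O[Si](CC)(CC)CC)c([Li])c2O1 | intermediate
8 | lithium (2S)-2-(prop-1-en-2-yl)-7-(triethylsilyl)-4-(triethylsilyloxy)-2,3-dihydro-1-benzofuran-6-olate | C=C(C)[C@@H]1Cc2c(O[Si](CC)(CC)CC)cc([O-])c([Si](CC)(CC)CC)c2O1.[Li+] | intermediate
9 | (2S)-2-(prop-1-en-2-yl)-7-(triethylsilyl)-4-(triethylsilyloxy)-2,3-dihydro-1-benzofuran-6-yl trifluoromethanesulfonate | C=C(C)[C@@H]1Cc2c(O[Si](CC)(CC)CC)cc(OS(=O)(=O)C(F)(F)F)c([Si](CC)(CC)CC)c2O1 | intermediate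
10 | (2S)-4-hydroxy-2-(prop-1-en-2-yl)-7-(triethylsilyl)-2,3-dihydro-1-benzofuran-6-yl trifluoromethanesulfonate | C=C(C)[C@@H]1Cc2c(O)cc(OS(=O)(=O)C(F)(F)F)c([Si](CC)(CC)CC)c2O1 | intermediate
11 | (2S)-4-(methoxymethoxy)-2-(prop-1-en-2-yl)-7-(triethylsilyl)-2,3-dihydro-1-benzofuran-6-yl trifluoromethanesulfonate | C=C(C)[C@@H]1Cc2c(OCOC)cc(OS(=O)(=O)C(F)(F)F)c([Si](CC)(CC)CC)c2O1 | intermediate
12 | (S)-2-methylbutanoic acid | OC(=O)[C@@H](C)CC | starting material
13 | caesium (S)-2-methylbutanoate | [Cs+].[O-]C(=O)[C@@H](C)CC | intermediate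
14 | (2S)-4-(methoxymethoxy)-2-(prop-1-en-2-yl)-6,7-didehydro-2,3-dihydro-1-benzofuran (C6–C7 aryne) | C=C(C)[C@@H]1CC2=C(O1)C#CC=C2OCOC | intermediate
15 | caesium salt of the C7 carbanion of (2S)-4-(methoxymethoxy)-2-(prop-1-en-2-yl)-2,3-dihydro-1-benzofuran-6-yl (S)-2-methylbutanoate | C=C(C)[C@@H]1Cc2c(OCOC)cc(OC(=O)[C@@H](C)CC)[c-]c2O1.[Cs+] | intermediate
16 | caesium (2S)-4-(methoxymethoxy)-7-[(S)-2-methylbutanoyl]-2-(prop-1-en-2-yl)-2,3-dihydro-1-benzofuran-6-olate | C=C(C)[C@@H]1Cc2c(OCOC)cc([O-])c(C(=O)[C@@H](C)CC)c2O1.[Cs+] | intermediate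
17 | (S)-1-[(2S)-6-hydroxy-4-(methoxymethoxy)-2-(prop-1-en-2-yl)-2,3-dihydro-1-benzofuran-7-yl]-2-methylbutan-1-one | C=C(C)[C@@H]1Cc2c(OCOC)cc(O)c(C(=O)[C@@H](C)CC)c2O1 | intermediate
18 | (S)-1-[(2S)-4,6-dihydroxy-2-(prop-1-en-2-yl)-2,3-dihydro-1-benzofuran-7-yl]-2-methylbutan-1-one | C=C(C)[C@@H]1Cc2c(O)cc(O)c(C(=O)[C@@H](C)CC)c2O1 | intermediate
19 | Eschenmoser's salt (N,N-dimethylmethyleneiminium iodide) | C=[N+](C)C.[I-] | starting material
20 | (S)-1-[(2S)-5-[(dimethylamino)methyl]-4,6-dihydroxy-2-(prop-1-en-2-yl)-2,3-dihydro-1-benzofuran-7-yl]-2-methylbutan-1-one | C=C(C)[C@@H]1Cc2c(O)c(CN(C)C)c(O)c(C(=O)[C@@H](C)CC)c2O1 | intermediate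
21 | pentan-3-one | CCC(=O)CC | starting material
22 | (Z)-3-(trimethylsilyloxy)pent-2-ene | C/C=C(/CC)O[Si](C)(C)C | intermediate
23 | malonyl dichloride | O=C(Cl)CC(=O)Cl | starting material
24 | 6-ethyl-4-hydroxy-5-methyl-2H-pyran-2-one | CCc1oc(=O)cc(O)c1C | intermediate
25 | (2S)-6-hydroxy-5-methylidene-7-[(S)-2-methylbutanoyl]-2-(prop-1-en-2-yl)-2,3-dihydro-1-benzofuran-4(5H)-one (ortho-quinone methide) | C=C(C)[C@@H]1CC2=C(O1)C(C(=O)[C@@H](C)CC)=C(O)C(=C)C2=O | intermediate
26 | CNP0261501.1, 3-{[(2S)-4,6-dihydroxy-7-[(2S)-2-methylbutanoyl]-2-(prop-1-en-2-yl)-2,3-dihydro-1-benzofuran-5-yl]methyl}-6-ethyl-4-hydroxy-5-methyl-2H-pyran-2-one | C=C(C)[C@@H]1Cc2c(O)c(Cc3c(O)c(C)c(CC)oc3=O)c(O)c(C(=O)[C@@H](C)CC)c2O1 | target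

Total step count: 12. Longest linear sequence: 10 (steps 1–9 and 12). Steps 10 and 11 form the pyrone branch.

Steps most likely to fail

**Step 7.**
- What may go wrong: the C7 anion may be quenched faster than it attacks the carbonyl, either by adventitious protons or by pulling the α-proton of its own ester, so that O-arylation stops short of C–C bond formation.
- Fluoride attack on the crowded silicon may also lag behind sulfonyl transfer from the triflate.
- Fallback (aryllithium acylation in place of aryne chemistry), setting out from 4 and 12 and rejoining at 18: both phenols of 4 are capped with MOMCl/i-Pr2NEt to give the bis-MOM ether F1, and NBS at low temperature gives the 7-bromide F2. Acid 12 is turned with CDI and MeNHOMe·HCl into the Weinreb amide F3. Bromine–lithium exchange on F2 (n-BuLi, THF, −78 °C, with no silyl group present to migrate) gives the chelated aryllithium F4, which adds to F3 to give the bis-MOM ketone F5 after work-up. Catalytic HCl in MeOH then frees both phenols to give 18.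

**Step 2.**
- What may go wrong: loss of iodine from the electron-rich halotriol under base, slow oxidative addition at the doubly ortho-oxygenated carbon, or weak enantioinduction on this crowded ring.
- A modest shortfall in enantiopurity alone would not need the fallback, since after step 7 any 2R material is a diastereomer that can be removed by chromatography or crystallisation.
- Fallback (stereospecific epoxide opening in place of palladium catalysis), setting out from 1 and rejoining at 5: C-prenylation of 1 with prenyl bromide in aqueous KOH gives 2-prenylphloroglucinol F6, and TBSCl/imidazole gives the tris-TBS ether F7. Shi epoxidation with the ketone antipode that delivers the R epoxide gives the epoxide F8. TBAF frees the phenoxides, and one of the two equivalent flanking ones opens the epoxide 5-exo at the secondary carbon with inversion to give the 2S tertiary alcohol F9. Et3SiCl/imidazole silylates only the two phenols to give the bis-TES carbinol F10, and SOCl2/pyridine at 0 °C dehydrates the tertiary alcohol towards the methyl groups to give 5.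

**Step 4.**
- What may go wrong: attack of the bromine electrophile on the isopropenyl group, or insufficient discrimination between C5 and C7.
- Fallback (directed ortho-lithiation in place of halogenation and exchange), setting out from 5 and rejoining at 7: s-BuLi/TMEDA in Et2O at −78 → −20 °C should deprotonate C7 directly. The ring oxygen O1 is the only good coordinating group, and C5 is buried between two poorly directing triethylsilyloxy groups. The aryllithium 7 so formed then continues through the retro-Brook shift and triflation exactly as in step 5. This fallback makes no compound outside the list (F0).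

Further compounds
F1 | step 7 | (2S)-4,6-bis(methoxymethoxy)-2-(prop-1-en-2-yl)-2,3-dihydro-1-benzofuran | C=C(C)[C@@H]1Cc2c(OCOC)cc(OCOC)cc2O1
F2 | step 7 | (2S)-7-bromo-4,6-bis(methoxymethoxy)-2-(prop-1-en-2-yl)-2,3-dihydro-1-benzofuran | C=C(C)[C@@H]1Cc2c(OCOC)cc(OCOC)c(Br)c2O1
F3 | step 7 | (S)-N-methoxy-N,2-dimethylbutanamide | CON(C)C(=O)[C@@H](C)CC
F4 | step 7 | [(2S)-4,6-bis(methoxymethoxy)-2-(prop-1-en-2-yl)-2,3-dihydro-1-benzofuran-7-yl]lithium | C=C(C)[C@@H]1Cc2c(OCOC)cc(OCOC)c([Li])c2O1
F5 | step 7 | (S)-1-[(2S)-4,6-bis(methoxymethoxy)-2-(prop-1-en-2-yl)-2,3-dihydro-1-benzofuran-7-yl]-2-methylbutan-1-one | C=C(C)[C@@H]1Cc2c(OCOC)cc(OCOC)c(C(=O)[C@@H](C)CC)c2O1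
F6 | step 2 | 2-(3-methylbut-2-en-1-yl)benzene-1,3,5-triol | CC(C)=CCc1c(O)cc(O)cc1O
F7 | step 2 | 1,3,5-tris(tert-butyldimethylsilyloxy)-2-(3-methylbut-2-en-1-yl)benzene | CC(C)=CCc1c(O[Si](C)(C)C(C)(C)C)cc(O[Si](C)(C)C(C)(C)C)cc1O[Si](C)(C)C(C)(C)C
F8 | step 2 | (3R)-2,2-dimethyl-3-[2,4,6-tris(tert-butyldimethylsilyloxy)benzyl]oxirane | CC1(C)O[C@@H]1Cc2c(O[Si](C)(C)C(C)(C)C)cc(O[Si](C)(C)C(C)(C)C)cc2O[Si](C)(C)C(C)(C)C
F9 | step 2 | (2S)-2-(2-hydroxypropan-2-yl)-2,3-dihydro-1-benzofuran-4,6-diol | CC(C)(O)[C@@H]1Cc2c(O)cc(O)cc2O1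
F10 | step 2 | 2-[(2S)-4,6-bis(triethylsilyloxy)-2,3-dihydro-1-benzofuran-2-yl]propan-2-ol | CC(C)(O)[C@@H]1Cc2c(O[Si](CC)(CC)CC)cc(O[Si](CC)(CC)CC)cc2O1
F0 | step 4 | none | none
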